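**Strategy.** Everything rests on a temporary C5–C11 bond. In the target the lactone carbonyl C11 hangs on C9 and O7 and lies across the nine-membered ring (C1–C9) from C5. Tying C11 to C5 folds that ring into a bicyclo[4.3.1]decenone, a cyclohexanone (C5, C6, C7, C8, C9, C11) bridged by a cycloheptene (C1–C4). One transannular alkoxide-triggered Grob fragmentation then makes the O7–C11 lactone bond and the E C4=C5 alkene while C5–C11 breaks, so the γ-lactone closes and the Z,E-cyclononadiene is uncovered together. The precursor is this bicyclic ketone with an exo mesylate on C4, a triethylsilyl ether on C7 and C10 masked as a dimethyl acetal.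

Key step: step 14

Numbering: C1–C9 are the nine-membered ring, C10 is the CHOAc carbon on C1, C11 the lactone carbonyl on C9, C1′ the side-chain methine on C8.

Remark on the chemistry: C1 stops being a stereocentre in the last step. It is set (R), with the acetal cis to the C4 mesylate, because both groups are then pseudo-equatorial in the boat-like cycloheptene conformer in which C4–O is anti to C5–C11. The C1 epimer would push the acetal under the ring in that conformer.

Step 1
Reactants: 1 (S)-citronellal; 2 RAMP, (2R)-2-(methoxymethyl)pyrrolidin-1-amine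
Product: 3 (1E,3S)-N-[(2R)-2-(methoxymethyl)pyrrolidin-1-yl]-3,7-dimethyloct-6-en-1-imine
Conditions: CH2Cl2, MgSO4, 0 → 25 °C
Reagents that add atoms: none
Why: Condensation of the aldehyde with the 1,1-dialkylhydrazine (Enders hydrazone formation) should give the E hydrazone without touching C1′.

Step 2
Reactants: 3 hydrazone; 4 2-bromo-N-methoxy-N-methylacetamide
Product: 6 (3S,4S)-N-methoxy-3-[(E)-{[(2R)-2-(methoxymethyl)pyrrolidin-1-yl]imino}methyl]-N,4,8-trimethylnon-7-enamide, via lithium azaenolate 5 (not isolated)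
Conditions: LiN(i-Pr)2, THF, 0 °C; then 4, −100 → −78 °C
Reagents that add atoms: none
Why: Enders RAMP-hydrazone α-alkylation, in which the chelated lithium azaenolate is attacked by the reactive α-bromo amide on the face away from the methoxymethyl arm, so the auxiliary sets C8 (S).

Step 3
Reactants: 6 alkylated hydrazone
Product: 7 (3S,4S)-3-formyl-N-methoxy-N,4,8-trimethylnon-7-enamide
Conditions: CuCl2·2H2O, THF–pH 7 phosphate buffer, 25 °C
Reagents that add atoms: water O
Why: Copper-assisted hydrolysis of the hydrazone should free the aldehyde under neutral conditions, sparing the trisubstituted alkene (no ozone) and the epimerisable C8.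

Step 4
Reactants: 7 aldehyde
Product: 9 (3S,4S)-N-methoxy-N-methyl-3-[(2S)-6-methylhept-5-en-2-yl]-4-(triethylsilyloxy)hex-5-enamide, via bromomagnesium alkoxide 8 (not isolated)
Conditions: CH2=CHMgBr, THF, −78 °C; then Et3SiOTf, 2,6-lutidine, −78 → 0 °C
Reagents that add atoms: vinylmagnesium bromide C=C[Mg]Br; triethylsilyl trifluoromethanesulfonate CC[Si](CC)(CC)OS(=O)(=O)C(F)(F)F
Why: Felkin–Anh addition of the Grignard reagent to the α-branched aldehyde (attack anti to the bulky C1′ branch) should set C7 (S), and silylation of the alkoxide in the same flask forestalls lactonisation onto the Weinreb amide.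

Step 5
Reactants: 9 silyl ether amide
Product: 10 (5S,6S)-2-methyl-5-[(2S)-6-methylhept-5-en-2-yl]-6-(triethylsilyloxy)octa-1,7-dien-3-one
Conditions: CH2=C(CH3)MgBr, THF, 0 °C
Reagents that add atoms: isopropenylmagnesium bromide CC(=C)[Mg]Br
Why: Weinreb ketone synthesis, the chelated tetrahedral adduct stopping the addition at the isopropenyl ketone.

Step 6
Reactants: 10 dienone
Product: 11 (4R,5S)-2-methyl-5-[(2S)-6-methylhept-5-en-2-yl]-4-(triethylsilyloxy)cyclohex-2-en-1-one
Conditions: second-generation Grubbs catalyst RuCl2(=CHPh)(PCy3)(H2IMes) (5 mol %), CH2Cl2, 40 °C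
Reagents that add atoms: none
Why: Ring-closing metathesis of the 1,7-diene should close the C5=C6 bond of the cyclohexenone, the hindered trisubstituted side-chain alkene staying out of the reaction.

Step 7
Reactants: 11 cyclohexenone; 12 acrolein
Product: 15 (2R,4S,5S)-2-[(1S)-1-hydroxyprop-2-en-1-yl]-2-methyl-5-[(2S)-6-methylhept-5-en-2-yl]-4-(triethylsilyloxy)cyclohexan-1-one, via lithium enolate 13 (not isolated), via zirconium enolate 14 (not isolated)
Conditions: LiBH(s-Bu)3, THF, −78 °C; Cp2ZrCl2, −78 → −40 °C; then 12, −78 °C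
Reagents that add atoms: none
Why: Conjugate reduction gives the C5 enolate regiospecifically, and its zirconium enolate aldol with acrolein should add on the face anti to the C7 silyloxy group (sets the quaternary C5) and, zirconium enolates being syn-selective whatever the enolate geometry, place the C4 oxygen syn to ring carbon C6 (sets C4 S).

Step 8
Reactants: 15 aldol
Product: 16 (2R,4S,5S)-2-methyl-5-[(2S)-6-methylhept-5-en-2-yl]-4-(triethylsilyloxy)-2-[(1S)-1-(trimethylsilyloxy)prop-2-en-1-yl]cyclohexan-1-one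
Conditions: Me3SiCl, imidazole, CH2Cl2, 0 °C
Reagents that add atoms: chlorotrimethylsilane C[Si](C)(C)Cl
Why: Silyl ether formation caps the C4 hydroxyl as a labile trimethylsilyl ether, which blocks retro-aldol cleavage during the enolate chemistry that follows.

Step 9
Reactants: 17 (E)-4,4-dimethoxybut-2-enal
Product: 18 (E)-4,4-dimethoxybut-2-en-1-ol
Conditions: NaBH4, MeOH, −10 °C
Reagents that add atoms: none
Why: Borohydride 1,2-reduction of the enal at the aldehyde carbon leaves the alkene and the acetal untouched.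

Step 10
Reactants: 18 allylic alcohol
Product: 19 (E)-4,4-dimethoxybut-2-en-1-yl methyl carbonate
Conditions: ClCO2Me, pyridine, CH2Cl2, 0 °C
Reagents that add atoms: methyl chloroformate COC(=O)Cl
Why: Acylation of the primary alcohol gives the linear allylic carbonate that iridium catalysts ionise.

Step 11
Reactants: 16 ketone; 19 allylic carbonate
Product: 21 (2R,4S,5R,6S)-6-[(2R)-1,1-dimethoxybut-3-en-2-yl]-2-methyl-5-[(2S)-6-methylhept-5-en-2-yl]-4-(triethylsilyloxy)-2-[(1S)-1-(trimethylsilyloxy)prop-2-en-1-yl]cyclohexan-1-one, via lithium enolate 20 (not isolated)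
Conditions: LiN(i-Pr)2, THF, −78 °C; then 19, [Ir(cod)Cl]2 (2 mol %), (Sa,S,S)-binaphthyl bis(1-phenylethyl)phosphoramidite (4 mol %), THF, −78 → 25 °C
Reagents that add atoms: none
Why: Iridium-catalysed branched-selective allylic alkylation of a ketone enolate, in which only C9 can be enolised (C5 is quaternary), the enolate should attack the substituted allyl terminus through its face anti to the C8 side chain (sets C9), and the ligand enantiomer is chosen to set C1 (R).

Step 12
Reactants: 21 diene ketone
Product: 23 (1R,2S,5R,6S,7R,8S)-5-(dimethoxymethyl)-2-hydroxy-1-methyl-7-[(2S)-6-methylhept-5-en-2-yl]-8-(triethylsilyloxy)bicyclo[4.3.1]dec-3-en-10-one, via trimethylsilyl ether 22 (not isolated)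
Conditions: second-generation Grubbs catalyst RuCl2(=CHPh)(PCy3)(H2IMes) (10 mol %), toluene, 80 °C; then MeOH, PPTS, 0 °C
Reagents that add atoms: none
Why: Ring-closing metathesis of the two cis (1,3-diaxial) vinyl groups should close the cycloheptene bridge, necessarily with a Z alkene, and mild methanolysis then removes the trimethylsilyl ether much faster than the triethylsilyl ether.

Step 13
Reactants: 23 bicyclic alcohol
Product: 24 (1R,2S,5R,6S,7R,8S)-5-(dimethoxymethyl)-1-methyl-7-[(2S)-6-methylhept-5-en-2-yl]-10-oxo-8-(triethylsilyloxy)bicyclo[4.3.1]dec-3-en-2-yl methanesulfonate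
Conditions: (MeSO2)2O, Et3N, CH2Cl2, −30 °C; used without chromatography
Reagents that add atoms: methanesulfonic anhydride CS(=O)(=O)OS(C)(=O)=O
Why: Sulfonylation of the secondary allylic alcohol with retention at C4, the anhydride keeping chloride out so that no allylic chloride can form.

Step 14
Reactants: 24 mesylate
Product: 27 (1S,2R,3Z,5E,8S,11R)-2-(dimethoxymethyl)-6-methyl-11-[(2S)-6-methylhept-5-en-2-yl]-9-oxabicyclo[6.2.1]undeca-3,5-dien-10-one, via C7 alkoxide 25 (not isolated), via hemiketal alkoxide 26 (not isolated)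
Conditions: Bu4NF (anhydrous), THF, −20 → 25 °C
Reagents that add atoms: none
Why: Proposed new method: fluoride cleaves the triethylsilyl ether, the C7 alkoxide adds across the boat cyclohexanone to the C11 carbonyl, and the resulting oxanorbornane hemiketal alkoxide fragments, its C11–C5 bond being anti-periplanar to C4–OMs, so that the lactone C=O and the C4=C5 alkene form as C11–C5 breaks. The closest known reaction is the Grob fragmentation of cyclic β-sulfonyloxy ketones set off by an external alkoxide adding to the carbonyl group, which gives an ester and an E-cycloalkene; here the alkoxide is internal and the ester is a lactone. The γ-lactone ring closes by 5-exo-trig attack of O7 on C11, while the nine-membered ring is not closed at all but set free by C–C cleavage. No stereocentre is formed; the E geometry of C4=C5 follows from the exo C4 mesylate (cis to the C5 methyl), which is anti to C11–C5 only in the boat-like cycloheptene conformer with C3 gauche to that methyl, a conformer favoured because the cis C1 acetal is pseudo-equatorial there too. The step needs fragmentation to outrun other base-induced paths, and the substrate secures this through the quaternary C5 (no enolisation toward C5, no E1cB loss of mesylate), the bridgehead C9–H and the Z alkene already locked in the seven-membered bridge.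

Step 15
Reactants: 27 lactone acetal
Product: 28 (1S,2R,3Z,5E,8S,11R)-6-methyl-11-[(2S)-6-methylhept-5-en-2-yl]-10-oxo-9-oxabicyclo[6.2.1]undeca-3,5-diene-2-carbaldehyde
Conditions: LiBF4, MeCN–H2O (50:1), 25 °C
Reagents that add atoms: water O
Why: Mild Lewis-acid acetal hydrolysis should release the β,γ-unsaturated aldehyde without opening the lactone or isomerising the diene.

Step 16
Reactants: 28 aldehyde
Product: 29 [(Z)-[(1S,3Z,5E,8S,11R)-6-methyl-11-[(2S)-6-methylhept-5-en-2-yl]-10-oxo-9-oxabicyclo[6.2.1]undeca-3,5-dien-2-ylidene]methyl] acetate (CNP0287742.1)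
Conditions: Ac2O, Et3N, DMAP, CH2Cl2, 0 → 25 °C
Reagents that add atoms: acetic anhydride CC(=O)OC(C)=O
Why: Enol acetate formation, in which deprotonation at C1 gives the conjugated trienolate that is acetylated on oxygen, the acetoxy group being expected cis to C9 because the other position suffers allylic 1,3-strain against C3 of the cis-diene.

**Compound list**

1 | (S)-citronellal, (3S)-3,7-dimethyloct-6-enal | O=CC[C@@H](C)CCC=C(C)C | starting material
2 | RAMP, (2R)-2-(methoxymethyl)pyrrolidin-1-amine | COC[C@H]1CCCN1N | starting material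
3 | (1E,3S)-N-[(2R)-2-(methoxymethyl)pyrrolidin-1-yl]-3,7-dimethyloct-6-en-1-imine | COC[C@H]1CCCN1/N=C/C[C@@H](C)CCC=C(C)C | intermediate
4 | 2-bromo-N-methoxy-N-methylacetamide | BrCC(=O)N(C)OC | starting material
5 | lithium azaenolate of 3 (E C=C, lithium on nitrogen) | COC[C@H]1CCCN1N([Li])/C=C/[C@@H](C)CCC=C(C)C | intermediate (not isolated)
6 | (3S,4S)-N-methoxy-3-[(E)-{[(2R)-2-(methoxymethyl)pyrrolidin-1-yl]imino}methyl]-N,4,8-trimethylnon-7-enamide | COC[C@H]1CCCN1/N=C/[C@@H](CC(=O)N(C)OC)[C@@H](C)CCC=C(C)C | intermediate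
7 | (3S,4S)-3-formyl-N-methoxy-N,4,8-trimethylnon-7-enamide | O=C[C@@H](CC(=O)N(C)OC)[C@@H](C)CCC=C(C)C | intermediate
8 | bromomagnesium alkoxide of (3S,4S)-4-hydroxy-N-methoxy-N-methyl-3-[(2S)-6-methylhept-5-en-2-yl]hex-5-enamide | C=C[C@H](O[Mg]Br)[C@@H](CC(=O)N(C)OC)[C@@H](C)CCC=C(C)C | intermediate (not isolated)
9 | (3S,4S)-N-methoxy-N-methyl-3-[(2S)-6-methylhept-5-en-2-yl]-4-(triethylsilyloxy)hex-5-enamide | C=C[C@H](O[Si](CC)(CC)CC)[C@@H](CC(=O)N(C)OC)[C@@H](C)CCC=C(C)C | intermediate
10 | (5S,6S)-2-methyl-5-[(2S)-6-methylhept-5-en-2-yl]-6-(triethylsilyloxy)octa-1,7-dien-3-one | C=C[C@H](O[Si](CC)(CC)CC)[C@@H](CC(=O)C(C)=C)[C@@H](C)CCC=C(C)C | intermediate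
11 | (4R,5S)-2-methyl-5-[(2S)-6-methylhept-5-en-2-yl]-4-(triethylsilyloxy)cyclohex-2-en-1-one (4,5-cis) | CC1=C[C@H](O[Si](CC)(CC)CC)[C@@H](CC1=O)[C@@H](C)CCC=C(C)C | intermediate
12 | acrolein | C=CC=O | starting material
13 | lithium enolate from 1,4-reduction of 11 (C11–O–Li, C11=C5) | [Li]OC1=C(C)C[C@H](O[Si](CC)(CC)CC)[C@@H](C1)[C@@H](C)CCC=C(C)C | intermediate (not isolated)
14 | chlorobis(cyclopentadienyl)zirconium enolate corresponding to 13 | Cl[Zr](OC1=C(C)C[C@H](O[Si](CC)(CC)CC)[C@@H](C1)[C@@H](C)CCC=C(C)C)(C1C=CC=C1)C1C=CC=C1 | intermediate (not isolated)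
15 | (2R,4S,5S)-2-[(1S)-1-hydroxyprop-2-en-1-yl]-2-methyl-5-[(2S)-6-methylhept-5-en-2-yl]-4-(triethylsilyloxy)cyclohexan-1-one | C=C[C@H](O)[C@@]1(C)C[C@H](O[Si](CC)(CC)CC)[C@@H](CC1=O)[C@@H](C)CCC=C(C)C | intermediate
16 | (2R,4S,5S)-2-methyl-5-[(2S)-6-methylhept-5-en-2-yl]-4-(triethylsilyloxy)-2-[(1S)-1-(trimethylsilyloxy)prop-2-en-1-yl]cyclohexan-1-one | C=C[C@H](O[Si](C)(C)C)[C@@]1(C)C[C@H](O[Si](CC)(CC)CC)[C@@H](CC1=O)[C@@H](C)CCC=C(C)C | intermediate
17 | (E)-4,4-dimethoxybut-2-enal | COC(OC)/C=C/C=O | starting material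
18 | (E)-4,4-dimethoxybut-2-en-1-ol | COC(OC)/C=C/CO | intermediate
19 | (E)-4,4-dimethoxybut-2-en-1-yl methyl carbonate | COC(OC)/C=C/COC(=O)OC | intermediate
20 | lithium enolate of 16 (C11–O–Li, C11=C9) | [Li]OC1=C[C@@H]([C@@H](C)CCC=C(C)C)[C@@H](O[Si](CC)(CC)CC)C[C@]1(C)[C@@H](O[Si](C)(C)C)C=C | intermediate (not isolated)
21 | (2R,4S,5R,6S)-6-[(2R)-1,1-dimethoxybut-3-en-2-yl]-2-methyl-5-[(2S)-6-methylhept-5-en-2-yl]-4-(triethylsilyloxy)-2-[(1S)-1-(trimethylsilyloxy)prop-2-en-1-yl]cyclohexan-1-one | COC(OC)[C@H](C=C)[C@H]1C(=O)[C@@](C)([C@@H](O[Si](C)(C)C)C=C)C[C@H](O[Si](CC)(CC)CC)[C@@H]1[C@@H](C)CCC=C(C)C | intermediate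
22 | (1R,2S,5R,6S,7R,8S)-5-(dimethoxymethyl)-1-methyl-7-[(2S)-6-methylhept-5-en-2-yl]-8-(triethylsilyloxy)-2-(trimethylsilyloxy)bicyclo[4.3.1]dec-3-en-10-one | COC(OC)[C@@H]1/C=C\[C@H](O[Si](C)(C)C)[C@@]2(C)C[C@H](O[Si](CC)(CC)CC)[C@H]([C@@H](C)CCC=C(C)C)[C@@H]1C2=O | intermediate (not isolated)
23 | (1R,2S,5R,6S,7R,8S)-5-(dimethoxymethyl)-2-hydroxy-1-methyl-7-[(2S)-6-methylhept-5-en-2-yl]-8-(triethylsilyloxy)bicyclo[4.3.1]dec-3-en-10-one | COC(OC)[C@@H]1/C=C\[C@H](O)[C@@]2(C)C[C@H](O[Si](CC)(CC)CC)[C@H]([C@@H](C)CCC=C(C)C)[C@@H]1C2=O | intermediate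
24 | (1R,2S,5R,6S,7R,8S)-5-(dimethoxymethyl)-1-methyl-7-[(2S)-6-methylhept-5-en-2-yl]-10-oxo-8-(triethylsilyloxy)bicyclo[4.3.1]dec-3-en-2-yl methanesulfonate (key-step precursor; mesylate and acetal cis, both cis to the bridgehead methyl) | COC(OC)[C@@H]1/C=C\[C@H](OS(C)(=O)=O)[C@@]2(C)C[C@H](O[Si](CC)(CC)CC)[C@H]([C@@H](C)CCC=C(C)C)[C@@H]1C2=O | intermediate
25 | tetrabutylammonium C7 alkoxide of 24 (silyl group removed) | CCCC[N+](CCCC)(CCCC)CCCC.COC(OC)[C@@H]1/C=C\[C@H](OS(C)(=O)=O)[C@@]2(C)C[C@H]([O-])[C@H]([C@@H](C)CCC=C(C)C)[C@@H]1C2=O | intermediate (not isolated)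
26 | tetrabutylammonium hemiketal alkoxide (O7 bonded to C11, oxanorbornane with O– on C11) | CCCC[N+](CCCC)(CCCC)CCCC.COC(OC)[C@@H]1/C=C\[C@H](OS(C)(=O)=O)[C@@]2(C)C[C@@H]3O[C@@]2([O-])[C@H]1[C@H]3[C@@H](C)CCC=C(C)C | intermediate (not isolated)
27 | (1S,2R,3Z,5E,8S,11R)-2-(dimethoxymethyl)-6-methyl-11-[(2S)-6-methylhept-5-en-2-yl]-9-oxabicyclo[6.2.1]undeca-3,5-dien-10-one (key-step product) | COC(OC)[C@@H]1/C=C\C=C(/C)C[C@@H]2OC(=O)[C@H]1[C@H]2[C@@H](C)CCC=C(C)C | intermediate
28 | (1S,2R,3Z,5E,8S,11R)-6-methyl-11-[(2S)-6-methylhept-5-en-2-yl]-10-oxo-9-oxabicyclo[6.2.1]undeca-3,5-diene-2-carbaldehyde | O=C[C@@H]1/C=C\C=C(/C)C[C@@H]2OC(=O)[C@H]1[C@H]2[C@@H](C)CCC=C(C)C | intermediate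
29 | [(Z)-[(1S,3Z,5E,8S,11R)-6-methyl-11-[(2S)-6-methylhept-5-en-2-yl]-10-oxo-9-oxabicyclo[6.2.1]undeca-3,5-dien-2-ylidene]methyl] acetate | CC(=O)O/C=C1/C=C\C=C(/C)C[C@@H]2OC(=O)[C@H]1[C@H]2[C@@H](C)CCC=C(C)C | target

**Count.** Total: 16 steps. Longest linear sequence: 14 steps (steps 1–8 and 11–16); steps 9 and 10 make the allylic carbonate.

**Steps most likely to fail**

1. Step 14 (proposed new method). After desilylation the C7 alkoxide may not close onto the hindered bridging carbonyl, or the hemiketal may revert faster than it fragments, so that only loss of the silyl group is seen; fluoride-induced ionisation of the allylic mesylate is a second loss channel. The fallback uses the known intermolecular form of the same fragmentation. It sets out from 24: NaOMe in MeOH–THF at 0 °C should add methoxide to C11 and fragment the bicycle to the nine-membered E,Z-dienyl methyl ester that still carries the C7 silyl ether, F1. Bu4NF buffered with acetic acid then frees the C7 hydroxy ester, F2, which should lactonise on warming with PPTS in toluene. The route is rejoined at 27.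

2. Step 11. The enolate carbon C9 sits between the C8 branch and a carbonyl flanked by a quaternary centre, so attack on the allyl–iridium complex may be slow, may turn to the unsubstituted terminus (linear product), or proton exchange may erode C9. The fallback moves the regiocontrol from the catalyst into the electrophile. Vinylmagnesium bromide and dimethoxyacetaldehyde give, after lipase resolution, (S)-1,1-dimethoxybut-3-en-2-ol, F3, which is converted into its methyl carbonate, (S)-1,1-dimethoxybut-3-en-2-yl methyl carbonate, F4. Setting out from 16, lithium enolate 20 is transmetallated with CuI and alkylated with F4 under RhCl(PPh3)3/P(OMe)3 catalysis. This rhodium allylic substitution is known to keep the position and configuration of the secondary carbonate, so C1 comes from F4 and C9 again from attack anti to the C8 side chain. The route is rejoined at 21.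

3. Step 7. The zirconium enolate may react through a closed chair transition state that gives the C4 epimer, or the hindered enolate may add sluggishly and allow retro-aldol equilibration, so that the carbinol configuration is mixed. The fallback builds C4 by addition to an aldehyde instead of by an aldol. Setting out from 11, conjugate reduction with LiBH(s-Bu)3 and trapping of enolate 13 with gaseous formaldehyde (again anti to the C7 silyloxy group) gives the hydroxymethyl ketone, F5. Dess–Martin oxidation gives the keto aldehyde, F6. Vinylmagnesium bromide at −78 °C then adds to the aldehyde anti to the C5–C11 bond and past the small methyl group (polar Felkin–Anh and Cornforth models agree), which gives the (S) carbinol. The route is rejoined at 15.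

**Further compounds**

F1 | step 14 | methyl (1S,2R,3Z,5E,8S,9R)-2-(dimethoxymethyl)-6-methyl-9-[(2S)-6-methylhept-5-en-2-yl]-8-(triethylsilyloxy)cyclonona-3,5-diene-1-carboxylate | COC(OC)[C@@H]1/C=C\C=C(/C)C[C@H](O[Si](CC)(CC)CC)[C@H]([C@@H](C)CCC=C(C)C)[C@@H]1C(=O)OC
F2 | step 14 | methyl (1S,2R,3Z,5E,8S,9R)-2-(dimethoxymethyl)-8-hydroxy-6-methyl-9-[(2S)-6-methylhept-5-en-2-yl]cyclonona-3,5-diene-1-carboxylate | COC(OC)[C@@H]1/C=C\C=C(/C)C[C@H](O)[C@H]([C@@H](C)CCC=C(C)C)[C@@H]1C(=O)OC
F3 | step 11 | (S)-1,1-dimethoxybut-3-en-2-ol | COC(OC)[C@@H](O)C=C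
F4 | step 11 | (S)-1,1-dimethoxybut-3-en-2-yl methyl carbonate | COC(OC)[C@@H](OC(=O)OC)C=C
F5 | step 7 | (2R,4S,5S)-2-(hydroxymethyl)-2-methyl-5-[(2S)-6-methylhept-5-en-2-yl]-4-(triethylsilyloxy)cyclohexan-1-one | OC[C@@]1(C)C[C@H](O[Si](CC)(CC)CC)[C@@H](CC1=O)[C@@H](C)CCC=C(C)C
F6 | step 7 | (1R,4S,5S)-1-methyl-4-[(2S)-6-methylhept-5-en-2-yl]-2-oxo-5-(triethylsilyloxy)cyclohexane-1-carbaldehyde | O=C[C@@]1(C)C[C@H](O[Si](CC)(CC)CC)[C@@H](CC1=O)[C@@H](C)CCC=C(C)C
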